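## Plan

- Numbering: ring A is the dibromopyrrole (N1); ring B the lactam N1–C6–C10–N14–C15(=O)–C(pyrrole); ring C the pyrrolidine C10–C11–C12–C13–N14; ring D the guanidine C6–N7(Me)–C8(NH2)=N9–C10. The drawn enantiomer is (6S,10R).
- Retrosynthesis: the C8–NH2 guanidine is traced to a urea, the aminal bond N1–C6 is cut (ring B opens), C6 is raised to a hydantoin carbonyl, N9–C10 is traded for C10–CO2Me (Curtius), and last C6–C10 and N14–C15 are cut together.
- Enabling feature: the quaternary aminal carbon C10 carries N14 acylated by C15 of ring A and, next to it, C6 with MeN7. This is the N-acyl α-amino carboxamide pattern of an isocyanide three-component adduct (C6/MeN7 from methyl isocyanide, C15 from the pyrrole acid, ring C from a cyclic ketimine whose ester masks N9).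
- Forward: ring C comes from proline; the coupling joins all three fragments at C10 without closing a ring; ring D closes as a spiro-hydantoin after the Curtius shift; ring B closes by attack of N1 on a C6 N-acyliminium ion; the urea is exchanged for the guanidine last.
- Stereochemistry: C10 is set in the coupling by a chiral phosphoric acid (all components are achiral) and kept with retention through the Curtius shift; C6 follows from C10 because ring B can only close cis to ring D.

Key step: step 3

Assumption: one antipode of the phosphoric acid is taken to deliver the (2R)-adduct 8; the first experiment shows which, and that is the one used.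

## Route

Step 1
Reactants: 1 L-proline methyl ester hydrochloride
Product: 3 methyl 3,4-dihydro-2H-pyrrole-5-carboxylate, via N-chloroproline methyl ester 2 (not isolated)
Conditions: Et3N (1 equiv), t-BuOCl, Et2O, −10 °C; then Et3N, rt; short-path distillation, used at once
Reagents that add atoms: none
Why: N-chlorination of the secondary amine followed by base-induced 1,2-dehydrochlorination toward the acidic α-C–H is an established route to cyclic α-imino esters and should give the conjugated ketimine, the proline stereocentre being erased on purpose.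

Step 2
Reactants: 4 N-methylformamide
Product: 5 methyl isocyanide
Conditions: TsCl, quinoline, 75 °C, 15 mmHg, distilled into a −78 °C trap (kept cold, handled as a solution)
Reagents that add atoms: none
Why: Dehydration of an N-monosubstituted formamide with a sulfonyl chloride and a high-boiling amine is the standard isocyanide synthesis, and the volatile product leaves the mixture as it forms.

Step 3
Reactants: 3 methyl 3,4-dihydro-2H-pyrrole-5-carboxylate; 5 methyl isocyanide; 6 4,5-dibromo-1H-pyrrole-2-carboxylic acid
Product: 8 methyl (2R)-1-(4,5-dibromo-1H-pyrrole-2-carbonyl)-2-(methylcarbamoyl)pyrrolidine-2-carboxylate, via O-acyl imidate 7 (not isolated)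
Conditions: 3,3'-bis(2,4,6-triisopropylphenyl)-1,1'-binaphthyl-2,2'-diyl hydrogen phosphate (10 mol %, the antipode that gives (2R)-8), 4 Å MS, CH2Cl2, −20 °C → rt
Reagents that add atoms: none
Why: Proposed new method: acid 6, hydrogen-bonded to the chiral phosphoric acid as a heterodimer, protonates ketimine 3 at N14, the carbon of isocyanide 5 attacks C10 of the resulting chiral ion pair (C6–C10), the carboxylate adds to the nitrilium ion to give imidate 7, and an irreversible Mumm O-to-N acyl shift through a five-membered transition state forms N14–C15. The closest known reactions are the Joullié–Ugi three-component coupling of cyclic imines, ketimines included, in racemic form and the chiral phosphoric acid-catalysed enantioselective four-component Ugi reaction of aldimines; a catalytic enantioselective version on a ketimine ester is not known. No ring is closed; two skeletal bonds and the single stereocentre C10 are formed. The (R)-configuration at C10 has to come from enantiofacial attack of the isocyanide inside the phosphate-bound iminium ion pair, where the ester carbonyl offers a second hydrogen-bond acceptor that fixes the planar cation against the 3,3'-aryl groups of the catalyst. The step needs attack at C10 to outrun enamine tautomerisation and needs acyl transfer to N14 only; the ester raises the electrophilicity of the ketimine carbon, N14 is the only amine present, and the pyrrole N–H is not nucleophilic in acidic medium. Low temperature and the higher acidity of the heterodimer compared with free 6 are relied on to suppress the uncatalysed racemic pathway.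

Step 4
Reactants: 8 methyl (2R)-1-(4,5-dibromo-1H-pyrrole-2-carbonyl)-2-(methylcarbamoyl)pyrrolidine-2-carboxylate
Product: 9 (2R)-1-(4,5-dibromo-1H-pyrrole-2-carbonyl)-2-(methylcarbamoyl)pyrrolidine-2-carboxylic acid
Conditions: LiOH, THF/H2O, 0 °C → rt; then 1 M HCl to pH 3, 0 °C; crude acid used cold and at once
Reagents that add atoms: lithium hydroxide, [Li+].[OH-]
Why: Saponification of the methyl ester, activated by the two electron-withdrawing groups on C10, should outpace attack on either amide, and C10 carries no hydrogen and cannot epimerise; should the pyrrolide close onto the ester, hydroxide reopens the resulting N-acylpyrrole to the same carboxylate.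

Step 5
Reactants: 9 (2R)-1-(4,5-dibromo-1H-pyrrole-2-carbonyl)-2-(methylcarbamoyl)pyrrolidine-2-carboxylic acid
Product: 12 (5R)-1-(4,5-dibromo-1H-pyrrole-2-carbonyl)-8-methyl-1,6,8-triazaspiro[4.4]nonane-7,9-dione, via acyl azide 10 (not isolated), via isocyanate 11 (not isolated)
Conditions: (PhO)2P(O)N3, Et3N, PhMe, 0 °C → rt; then 85 °C
Reagents that add atoms: diphenylphosphoryl azide, [N-]=[N+]=NP(=O)(Oc1ccccc1)Oc1ccccc1
Why: Curtius rearrangement: the carboxylate is converted into acyl azide 10, which on heating loses N2 with a concerted 1,2-shift of C10 (retention of configuration) to isocyanate 11, and the neighbouring N7–H amide then adds to the isocyanate carbon in a five-membered closure of ring D, the known path from malonamic acids to 5,5-disubstituted hydantoins.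

Step 6
Reactants: 12 (5R)-1-(4,5-dibromo-1H-pyrrole-2-carbonyl)-8-methyl-1,6,8-triazaspiro[4.4]nonane-7,9-dione
Product: 13 (5R)-1-(4,5-dibromo-1H-pyrrole-2-carbonyl)-9-hydroxy-8-methyl-1,6,8-triazaspiro[4.4]nonan-7-one (hemiaminal at C6, both epimers)
Conditions: i-Bu2AlH (4 equiv), THF, −78 °C; aq. potassium sodium tartrate
Reagents that add atoms: none
Why: Regioselective hydride reduction of a 3-alkylhydantoin at its imide-type carbonyl (here C6) to the 4-hydroxyimidazolidin-2-one is known; the first equivalents of i-Bu2AlH deprotonate the pyrrole N–H and N9–H and so deactivate the C15 amide and the C8 urea, C6=O stays electrophilic because sp3 C10 insulates it from N9, and the aluminium alkoxide persists at −78 °C so that no ring-opened alcohol should form.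

Step 7
Reactants: 13 (5R)-1-(4,5-dibromo-1H-pyrrole-2-carbonyl)-9-hydroxy-8-methyl-1,6,8-triazaspiro[4.4]nonan-7-one
Product: 14 (6S,10R)-7-N-methyldibromophakellstatin (the tetracycle of the target with C8 as urea carbonyl and N9–H)
Conditions: CF3CO2H, CH2Cl2, 0 °C → rt
Reagents that add atoms: none
Why: Acid ionises the hemiaminal to the urea-stabilised N7=C6 N-acyliminium ion, which cannot tautomerise because C10 is quaternary, and N1, held by the N14–C15 tether, closes ring B in a 6-exo-trig α-ureidoalkylation; only the face of C6 syn to N14 is within reach, so the cis-fused (6S) aminal follows from C10, and C-alkylation is disfavoured because the only free pyrrole carbon is deactivated by the adjacent carbonyl and two bromine atoms.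

Step 8
Reactants: 14 (6S,10R)-7-N-methyldibromophakellstatin
Product: 16 (−)-7-N-methyldibromophakellin, via O-ethylisouronium tetrafluoroborate 15 (not isolated)
Conditions: Et3OBF4 (1.2 equiv), CH2Cl2, rt; then NH3, MeOH, sealed tube, 60 °C
Reagents that add atoms: ammonia, N
Why: O-Ethylation of the urea with Meerwein's salt (the urea oxygen, fed by two nitrogen lone pairs, should be more nucleophilic than that of the electron-poor pyrrole lactam) gives isouronium salt 15, and ammonia then adds to C8 and expels ethanol, the classical urea-to-guanidine exchange, without touching the two aminal stereocentres.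

## Compound list

1 | L-proline methyl ester hydrochloride | Cl.COC(=O)[C@@H]1CCCN1 | starting material
2 | methyl (2S)-1-chloropyrrolidine-2-carboxylate | COC(=O)[C@@H]1CCCN1Cl | intermediate
3 | methyl 3,4-dihydro-2H-pyrrole-5-carboxylate | COC(=O)C1=NCCC1 | intermediate
4 | N-methylformamide | CNC=O | starting material
5 | methyl isocyanide | C[N+]#[C-] | intermediate
6 | 4,5-dibromo-1H-pyrrole-2-carboxylic acid | OC(=O)c1cc(Br)c(Br)[nH]1 | starting material
7 | methyl (2R)-2-[(4,5-dibromo-1H-pyrrole-2-carbonyl)oxy(methylimino)methyl]pyrrolidine-2-carboxylate (O-acyl imidate) | CN=C(OC(=O)c1cc(Br)c(Br)[nH]1)[C@@]1(C(=O)OC)CCCN1 | intermediate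
8 | methyl (2R)-1-(4,5-dibromo-1H-pyrrole-2-carbonyl)-2-(methylcarbamoyl)pyrrolidine-2-carboxylate | CNC(=O)[C@@]1(C(=O)OC)CCCN1C(=O)c1cc(Br)c(Br)[nH]1 | intermediate
9 | (2R)-1-(4,5-dibromo-1H-pyrrole-2-carbonyl)-2-(methylcarbamoyl)pyrrolidine-2-carboxylic acid | CNC(=O)[C@@]1(C(=O)O)CCCN1C(=O)c1cc(Br)c(Br)[nH]1 | intermediate
10 | (2R)-1-(4,5-dibromo-1H-pyrrole-2-carbonyl)-2-(methylcarbamoyl)pyrrolidine-2-carbonyl azide | CNC(=O)[C@@]1(C(=O)N=[N+]=[N-])CCCN1C(=O)c1cc(Br)c(Br)[nH]1 | intermediate
11 | (2S)-1-(4,5-dibromo-1H-pyrrole-2-carbonyl)-2-isocyanato-N-methylpyrrolidine-2-carboxamide (same spatial arrangement as 9; the descriptor changes by priority only) | CNC(=O)[C@@]1(N=C=O)CCCN1C(=O)c1cc(Br)c(Br)[nH]1 | intermediate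
12 | (5R)-1-(4,5-dibromo-1H-pyrrole-2-carbonyl)-8-methyl-1,6,8-triazaspiro[4.4]nonane-7,9-dione (spiro-hydantoin; spiro C5 = C10, C9 = C6) | CN1C(=O)N[C@@]2(CCCN2C(=O)c2cc(Br)c(Br)[nH]2)C1=O | intermediate
13 | (5R)-1-(4,5-dibromo-1H-pyrrole-2-carbonyl)-9-hydroxy-8-methyl-1,6,8-triazaspiro[4.4]nonan-7-one (both epimers at the carbinol carbon) | CN1C(=O)N[C@@]2(CCCN2C(=O)c2cc(Br)c(Br)[nH]2)C1O | intermediate
14 | (6S,10R)-7-N-methyldibromophakellstatin (tetracyclic urea) | CN1C(=O)N[C@]23CCCN2C(=O)c2cc(Br)c(Br)n2[C@H]13 | intermediate
15 | (6S,10S)-O-ethylisouronium tetrafluoroborate of 14 | CN1C(OCC)=[NH+][C@]23CCCN2C(=O)c2cc(Br)c(Br)n2[C@H]13.F[B-](F)(F)F | intermediate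
16 | (−)-7-N-methyldibromophakellin (6S,10R) | CN1C(N)=N[C@]23CCCN2C(=O)c2cc(Br)c(Br)n2[C@H]13 | target

## Step count and risks

Total steps: 8. Longest linear sequence: 7 (steps 1, 3, 4, 5, 6, 7, 8); step 2 is a one-step side branch.

**Step 3 (insufficient enantiofacial discrimination, or an unselective background coupling promoted by acid 6 alone).** The fallback sets out from 3, 5 and 6 and returns at 8. The three components are combined without the chiral acid in 2,2,2-trifluoroethanol at room temperature, the established racemic Joullié–Ugi mode for cyclic ketimines. This should give racemic methyl 1-(4,5-dibromo-1H-pyrrole-2-carbonyl)-2-(methylcarbamoyl)pyrrolidine-2-carboxylate F1. Preparative chromatography on a chiral stationary phase (amylose tris(3,5-dimethylphenylcarbamate)) should separate it into 8 and methyl (2S)-1-(4,5-dibromo-1H-pyrrole-2-carbonyl)-2-(methylcarbamoyl)pyrrolidine-2-carboxylate F2, which is set aside. Because C10 is quaternary, the resolved material cannot racemise later.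

**Step 8 (unselective O-alkylation, the C15 lactam oxygen competing with the urea, or sluggish ammonolysis of the isouronium salt).** The fallback sets out from 8 and returns at 16. It brings C8 in at the thiocarbonyl level, so that the last exchange becomes a sulfur-selective methylation.
- Ammonolysis of ester 8 (NH3, MeOH, 40 °C) should give the primary amide (2S)-1-(4,5-dibromo-1H-pyrrole-2-carbonyl)-N-methylpyrrolidine-2,2-dicarboxamide F3.
- Hofmann rearrangement under acidic aqueous conditions (PhI(OCOCF3)2, MeCN/H2O, rt), where isocyanate 11 is hydrolysed and not captured by the amide, should give (2R)-2-amino-1-(4,5-dibromo-1H-pyrrole-2-carbonyl)-N-methylpyrrolidine-2-carboxamide F4 as its trifluoroacetate.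
- 1,1'-Thiocarbonyldiimidazole and i-Pr2NEt in THF should close the 2-thiohydantoin (5R)-1-(4,5-dibromo-1H-pyrrole-2-carbonyl)-8-methyl-7-thioxo-1,6,8-triazaspiro[4.4]nonan-9-one F5.
- Reduction with i-Bu2AlH as in step 6 should give the hemiaminal (5R)-1-(4,5-dibromo-1H-pyrrole-2-carbonyl)-9-hydroxy-8-methyl-1,6,8-triazaspiro[4.4]nonane-7-thione F6.
- CF3CO2H as in step 7 should close ring B to the cyclic thiourea (6S,10R)-7-N-methyl-8-thioxo-dibromophakellstatin F7.
- MeI in acetone should alkylate sulfur only, giving the S-methylisothiouronium iodide F8, and NH3 in MeOH at 60 °C should displace methanethiol to reach 16.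

**Step 5 (acylation of the pyrrole nitrogen by the activated carboxyl group, or decarboxylation of the malonamic acid before the azide rearranges).** The fallback sets out from 8 and returns at 12. It reaches the isocyanate by a Lossen rearrangement, with no free acid and no acyl phosphate. NH2OH·HCl and KOH in MeOH should convert ester 8 into the hydroxamic acid (2R)-1-(4,5-dibromo-1H-pyrrole-2-carbonyl)-N-hydroxy-N'-methylpyrrolidine-2,2-dicarboxamide F9. 1,1'-Carbonyldiimidazole in MeCN should turn it into the dioxazolone (2S)-1-(4,5-dibromo-1H-pyrrole-2-carbonyl)-N-methyl-2-(5-oxo-1,4,2-dioxazol-3-yl)pyrrolidine-2-carboxamide F10. At 60 °C this should lose CO2 to give isocyanate 11, which closes as in step 5 to hydantoin 12.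

## Further compounds

F1 | step 3 | racemic methyl 1-(4,5-dibromo-1H-pyrrole-2-carbonyl)-2-(methylcarbamoyl)pyrrolidine-2-carboxylate | CNC(=O)C1(C(=O)OC)CCCN1C(=O)c1cc(Br)c(Br)[nH]1
F2 | step 3 | methyl (2S)-1-(4,5-dibromo-1H-pyrrole-2-carbonyl)-2-(methylcarbamoyl)pyrrolidine-2-carboxylate | CNC(=O)[C@]1(C(=O)OC)CCCN1C(=O)c1cc(Br)c(Br)[nH]1
F3 | step 8 | (2S)-1-(4,5-dibromo-1H-pyrrole-2-carbonyl)-N-methylpyrrolidine-2,2-dicarboxamide | CNC(=O)[C@@]1(C(N)=O)CCCN1C(=O)c1cc(Br)c(Br)[nH]1
F4 | step 8 | (2R)-2-amino-1-(4,5-dibromo-1H-pyrrole-2-carbonyl)-N-methylpyrrolidine-2-carboxamide | CNC(=O)[C@@]1(N)CCCN1C(=O)c1cc(Br)c(Br)[nH]1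
F5 | step 8 | (5R)-1-(4,5-dibromo-1H-pyrrole-2-carbonyl)-8-methyl-7-thioxo-1,6,8-triazaspiro[4.4]nonan-9-one | CN1C(=S)N[C@@]2(CCCN2C(=O)c2cc(Br)c(Br)[nH]2)C1=O
F6 | step 8 | (5R)-1-(4,5-dibromo-1H-pyrrole-2-carbonyl)-9-hydroxy-8-methyl-1,6,8-triazaspiro[4.4]nonane-7-thione (both carbinol epimers) | CN1C(=S)N[C@@]2(CCCN2C(=O)c2cc(Br)c(Br)[nH]2)C1O
F7 | step 8 | (6S,10R)-7-N-methyl-8-thioxo-dibromophakellstatin (cyclic thiourea) | CN1C(=S)N[C@]23CCCN2C(=O)c2cc(Br)c(Br)n2[C@H]13
F8 | step 8 | S-methylisothiouronium iodide of F7 | CN1C(SC)=[NH+][C@]23CCCN2C(=O)c2cc(Br)c(Br)n2[C@H]13.[I-]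
F9 | step 5 | (2R)-1-(4,5-dibromo-1H-pyrrole-2-carbonyl)-N-hydroxy-N'-methylpyrrolidine-2,2-dicarboxamide | CNC(=O)[C@@]1(C(=O)NO)CCCN1C(=O)c1cc(Br)c(Br)[nH]1
F10 | step 5 | (2S)-1-(4,5-dibromo-1H-pyrrole-2-carbonyl)-N-methyl-2-(5-oxo-1,4,2-dioxazol-3-yl)pyrrolidine-2-carboxamide | CNC(=O)[C@@]1(C2=NOC(=O)O2)CCCN1C(=O)c1cc(Br)c(Br)[nH]1
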